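## Retrosynthetic overview

1. Chain–ring C–C bond: formed by decarboxylative radical alkylation. The whole AcO(CH2)14 chain comes from 15-hydroxypentadecanoic acid 1 (as its acetate 2), whose carboxyl carbon leaves as CO2.
2. Core: the methyl group and the four anhydride carbons come from the inexpensive arene 2,3,4,5-tetramethoxytoluene 3. Oxidative dearomatisation gives quinone 4 in the flask, and its one free ring carbon captures the chain radical to give the fully substituted quinone 5.
3. Excision: the C(OMe)=C(OMe) edge of 5 is cut out by ozonolysis to bis(α-keto ester) 6, then oxidative loss of both ester carbons to diacid 7. This leaves O=C–C(Me)=C(chain)–C=O with the cis geometry fixed by the former ring.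
4. Rings: the carbocycle of 3 is a sacrificial template. The only ring of the target 8, the anhydride, forms last by spontaneous closure of 7.

Assumption: the target has no stereocentre and its only C=C bond is held Z by the ring, so no enantioselective step is needed; the side chain is read from the SMILES as 14 CH2 groups between the ring carbon and the acetate oxygen.

## Route

Step 1
Reactants: 1 15-hydroxypentadecanoic acid
Product: 2 15-acetoxypentadecanoic acid
Conditions: AcOH (solvent), H2SO4 (cat.), 100 °C, 4 h; pour into water, filter
Reagents that add atoms: acetic acid, CC(=O)O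
Why: Fischer esterification: in a large excess of acetic acid with acid catalysis the primary alcohol is acetylated, while the carboxyl group can only exchange with itself (any oligoester of 1 is re-opened by acidolysis), so 2 is the equilibrium product; no stereocentre is formed.

Step 2
Reactants: 3 2,3,4,5-tetramethoxytoluene (1,2,3,4-tetramethoxy-5-methylbenzene); 2 15-acetoxypentadecanoic acid
Product: 5 14-(4,5-dimethoxy-2-methyl-3,6-dioxocyclohexa-1,4-dien-1-yl)tetradecyl acetate, via coenzyme Q0 4 (not isolated)
Conditions: AgNO3 (0.2 equiv), (NH4)2S2O8 (1.2 equiv), MeCN/H2O 1:1, 40 °C, 1 h; concentrate to half volume (removes MeOH), re-dilute with MeCN; then 2 (1.5 equiv), (NH4)2S2O8 (2.0 equiv, aq., added over 1 h), 75 °C, 2 h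
Reagents that add atoms: water, O
Why: Proposed new method: persulfate oxidises monovalent to divalent silver, which takes the electron-rich para-dimethoxyarene 3 to its radical cation so that water adds at the two para ipso carbons and methanol is expelled (oxidative demethylation to the quinone, known with AgO/HNO3 or (NH4)2Ce(NO3)6), and the same AgNO3/(NH4)2S2O8 couple then decarboxylates 2 (Kochi–Anderson) to a primary alkyl radical that adds to the only unsubstituted ring carbon of 4 and is re-oxidised to the quinone (Jacobsen–Torssell alkylation, as in idebenone-type syntheses); the two known reactions are merely run in one flask, MeOH being stripped in between so that it cannot give hydroxymethyl radicals, and no stereocentre is formed.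

Step 3
Reactants: 5 14-(4,5-dimethoxy-2-methyl-3,6-dioxocyclohexa-1,4-dien-1-yl)tetradecyl acetate
Product: 8 Aspergillus acid E [14-(4-methyl-2,5-dioxo-2,5-dihydrofuran-3-yl)tetradecyl acetate], via bis(keto ester) 6 (not isolated), via maleic diacid 7 (not isolated)
Conditions: O3 (1.0–1.1 equiv), CH2Cl2/MeOH 9:1, −78 °C; Me2S (2 equiv), −78 → 0 °C, evaporate; 30% aq. H2O2 (4 equiv), THF/NaH2PO4–Na2HPO4 buffer (pH 7), 0 °C → rt; 1 M HCl, extract, concentrate from toluene
Reagents that add atoms: ozone, [O-][O+]=O (the two ester carbonyl oxygens of 6, lost again as CO2); hydrogen peroxide, OO (the ring oxygen of 8)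
Why: Proposed new method: electrophilic ozone should cleave the donor-substituted C(OMe)=C(OMe) bond of 5 in preference to the dialkyl enedione bond (Criegee ozonolysis of enol-ether-type alkenes to esters, as when veratroles give muconates), giving after Me2S the bis(α-keto ester) 6, whose very electrophilic keto groups add H2O2 and fragment with loss of methyl hydrogen carbonate (the known Baeyer–Villiger-type oxidative cleavage of α-keto acids and esters to carboxylic acids), and the resulting 2,3-dialkylmaleic acid 7 dehydrates spontaneously to the anhydride on acidification; the Z geometry is inherited from the six-membered ring, the tetrasubstituted alkene is too electron-poor to be ozonised or epoxidised at pH 7, and no stereocentre is formed.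

## Compound list

1 | 15-hydroxypentadecanoic acid | OCCCCCCCCCCCCCCC(=O)O | starting material
2 | 15-acetoxypentadecanoic acid | CC(=O)OCCCCCCCCCCCCCCC(=O)O | intermediate
3 | 2,3,4,5-tetramethoxytoluene (1,2,3,4-tetramethoxy-5-methylbenzene) | Cc1cc(OC)c(OC)c(OC)c1OC | starting material
4 | 2,3-dimethoxy-5-methyl-1,4-benzoquinone (coenzyme Q0) | CC1=CC(=O)C(OC)=C(OC)C1=O | intermediate
5 | 14-(4,5-dimethoxy-2-methyl-3,6-dioxocyclohexa-1,4-dien-1-yl)tetradecyl acetate | CC(=O)OCCCCCCCCCCCCCCC1=C(C)C(=O)C(OC)=C(OC)C1=O | intermediate
6 | dimethyl (3Z)-3-(14-acetoxytetradecyl)-4-methyl-2,5-dioxohex-3-enedioate | COC(=O)C(=O)/C(C)=C(/CCCCCCCCCCCCCCOC(C)=O)C(=O)C(=O)OC | intermediate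
7 | (2Z)-2-(14-acetoxytetradecyl)-3-methylbut-2-enedioic acid | OC(=O)/C(C)=C(/CCCCCCCCCCCCCCOC(C)=O)C(=O)O | intermediate
8 | Aspergillus acid E, 14-(4-methyl-2,5-dioxo-2,5-dihydrofuran-3-yl)tetradecyl acetate | CC(=O)OCCCCCCCCCCCCCCC1=C(C)C(=O)OC1=O | target

## Step count and risks

Total step count: 3. Longest linear sequence: 3 steps (1 → 2 → 5 → 8).

**Step 3 (highest risk).** Ozone may also attack the C(Me)=C(chain) bond of 5, or peroxide may epoxidise 6. The fallback sets out from 5 and comes back to the route at 7. Treat 5 with BCl3 (CH2Cl2, −78 → 0 °C), which removes both carbonyl-flanked methyl ethers by chelation-assisted cleavage and leaves the alkyl acetate alone. This gives the ene-diol 14-(4,5-dihydroxy-2-methyl-3,6-dioxocyclohexa-1,4-dien-1-yl)tetradecyl acetate F3. NaIO4 (4 equiv, THF/H2O, 0 °C → rt) then oxidises the ene-diol to the ring tetraketone and cleaves it as a hydrated vicinal polycarbonyl (Malaprade-type cleavage). The two former C–O carbons leave as CO2 and diacid 7 results, which closes to 8 on acidification as before. The site of cleavage is then fixed by where the oxygen atoms sit, not by the relative nucleophilicity of two alkenes.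

**Step 2.** The one-flask dearomatisation may be inefficient with catalytic silver, or the released methanol and the waxy acid may spoil the radical stage. The fallback sets out from 3 (with 2) and comes back at 5. Oxidise 3 with (NH4)2Ce(NO3)6 (MeCN/H2O, 0 °C) and isolate quinone 4. Separately convert 2 with DCC and H2O2 (CH2Cl2/Et2O, 0 °C) into bis(15-acetoxypentadecanoyl) peroxide F2. Heat 4 with F2 in AcOH at 90 °C: thermal homolysis, loss of CO2 and addition of the alkyl radical to 4 give 5 without silver or persulfate, and the second acyloxy half returns as acid 2.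

**Step 1 (lowest risk).** Acetylation may be incomplete or leave oligoesters of 1. The fallback sets out from 1 (with 3) and comes back at 5. Use the free hydroxy acid 1 itself in the step 2 procedure, since a primary alcohol should survive the AgNO3/(NH4)2S2O8 decarboxylation. This gives 2-(14-hydroxytetradecyl)-5,6-dimethoxy-3-methyl-1,4-benzoquinone F1. Acetylate F1 afterwards (Ac2O, pyridine, DMAP cat., CH2Cl2), where no carboxyl group competes, to reach 5.

Further compounds
F1 | step 1 | 2-(14-hydroxytetradecyl)-5,6-dimethoxy-3-methyl-1,4-benzoquinone | OCCCCCCCCCCCCCCC1=C(C)C(=O)C(OC)=C(OC)C1=O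
F2 | step 2 | bis(15-acetoxypentadecanoyl) peroxide | CC(=O)OCCCCCCCCCCCCCCC(=O)OOC(=O)CCCCCCCCCCCCCCOC(C)=O
F3 | step 3 | 14-(4,5-dihydroxy-2-methyl-3,6-dioxocyclohexa-1,4-dien-1-yl)tetradecyl acetate | CC(=O)OCCCCCCCCCCCCCCC1=C(C)C(=O)C(O)=C(O)C1=O
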